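**Structural features**

Pseudopentafuhalol D is an achiral, fully aromatic pentamer: five benzene rings A–E joined in a line by four diaryl ether oxygens, with twelve phenolic hydroxyls and no carbon substituent. Ring A is a 2,4,6-trihydroxyphenyl group whose ether carbon A4 lies between two hydroxyls. Ring B carries the ethers to A and to C on adjacent carbons B1 and B6 with hydroxyls at B3 and B5; ring C is etherified at C1 (to B) and C5 (to D) with vicinal hydroxyls at C3 and C4; ring D is pentaoxygenated, with the ethers to C and E on adjacent carbons D1 and D6 and hydroxyls at D3–D5; ring E is a 3,4,5-trihydroxyphenyl ether. There is no stereocentre, so no stereocentres adjoin and nothing configurational has to be set; the problem is purely one of regiochemistry among almost identical oxygen functions. The free polyphenol is fragile: the pyrogallol units of rings D and E and the highly oxygenated rings B and C oxidise to quinones in air, fastest in base, so every hydroxyl must stay masked until a final neutral deprotection. The real difficulty is the four C–O–C links, each between two electron-rich rings and three of them at carbons with ortho oxygen substituents (A4, B6, D6), where ether couplings are slow. The key step uses the position of the C4 hydroxyl of ring C, para to the ether carbon C1 and ortho to the ether carbon C5: a formyl group in its place activates fluoride leaving groups at both carbons and is afterwards oxidised to that hydroxyl. The same relation of an oxygen next to an ether carbon (B6 beside B1, D1 beside D6) recurs in rings B and D and lets both fragment phenols be made by the same formyl-to-hydroxyl tactic.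

**Logic of the disconnections**

25 to 24. The twelve O–CH2Ph bonds are cut. Benzyl ethers survive base, copper and peracid and all fall in one neutral hydrogenolysis, the only kind of last step the air-sensitive product tolerates. One protecting group covers all twelve hydroxyls and no orthogonality is needed. The forward step must go to completion on a large substrate and the product must be kept from air.

24 to 22 (through 23). The C4–O bond of ring C is traded for a C4–CHO bond. The carbon substituent is what turns ring C from an electron-rich arene into an electrophile. The forward oxidation must make the aryl group migrate, which the ortho and para oxygen donors favour, and must spare the other electron-rich rings.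

22 to 20, 10 and 18 (through 21). Both ether bonds at ring C are cut, oxygen–C1 and oxygen–C5. These carbons are para and ortho to the formyl group, and cutting at the central ring gives a two-ring, one-ring, two-ring convergence. The forward step must send 10 only to the para fluoride and leave the ortho fluoride for 18.

20 to 19. The benzyl–oxygen bond is cut; the forward alkylation must not touch the fluorides.

10 to 8 (through 9). The hydroxyl C–O bond on ring B goes back to a formyl group. That formyl group sits ortho to B1 and activates it for the ether bond to ring A, and its oxidation puts the free hydroxyl exactly at B6.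

8 to 4 and 6 (through 7). The bonds from ring B to the ring A oxygen (at B1) and to a benzyloxy oxygen (at B5) are cut, both ortho to the formyl group. Because 6 is symmetric, the first substitution has no site problem, and the crowded nucleophile 4 enters while the ring is most activated. The forward step needs clean mono-substitution by 4 and then fluoride displacement by an alkoxide without damage to the aldehyde.

6 to 5, and 4 to 2 (through 3) to 1. Benzyl–oxygen bonds are cut and the phenol C–O bond of 4 goes back to a formyl group. Compound 1 already holds the three ring A oxygens and the carbon that becomes the fourth.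

18 to 16 (through 17). The hydroxyl C–O bond at D1 goes back to a formyl group, which sits ortho to D6 and assists the coupling there.

16 to 14 and 15. The bond from D6 to the ring E oxygen is cut. Ring D carries three donors, so fluoride displacement is not realistic and a copper-catalysed coupling of a bromide ortho to the formyl group is used. The forward step must couple at a bromide flanked on both sides.

14 (through 13) and 15 to 12, and 12 to 11. Both halves of the DE fragment come from one aldehyde, by oxidation in one case and ring bromination in the other; 12 comes from 11 by cutting three benzyl–oxygen bonds.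

**Other disconnections considered**

Alternative 1: The cut lies inside ring D, whose six carbons would come from a four-carbon squarate and a two-carbon enol ether, with the D1–D6 bond formed last. Heating racemic cyclobutenone A1 should open the four-membered ring by a 4π electrocyclic process to a dienylketene, which closes by 6π electrocyclisation between the ketene carbon (D1) and the vinyl terminus (D6) and tautomerises to hydroquinone A2. In its favour, the most heavily oxygenated ring is built with each oxygen placed by connectivity, and the required carbonyl addition is the electronically matched one, since the carbonyl vinylogous to the weaker aryloxy donor is the more electrophilic. The D–O–E bond would come from addition–elimination of 14 on a squaric ester, with no copper and no crowded bromide; on this bond the alternative is the better of the two. Against it, A2 has two free hydroxyls (D1 and D4) that would have to be told apart in the union with 20, and a hydroquinone is oxidised easily under the basic conditions of that union. The D5 oxygen arrives as a methyl ether, which calls for a Lewis-acid demethylation at the end, and aryloxy squarates can lose the aryloxy group to the organometallic reagent. The rearrangement is neutral, metal-free and mechanistically as dependable as the substitutions of the chosen plan, and the step count to a DE nucleophile is about equal. It makes only ring D, however, so it would feed step 12 rather than replace it, and the extra differentiation and demethylation make the whole route longer.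

Alternative 2: The cut lies inside ring A, between the ester carbon and the aryloxy-bearing terminal carbon of triketide ester A3. NaOMe would bring the terminal carbanion onto the ester carbonyl in a Claisen condensation, and the resulting cyclohexanetrione would enolise to the ring A triol of A4. In its favour, the plan is biomimetic, ring A appears with its hydroxyls free (ten benzyl ethers instead of twelve) and the crowded phenoxide 4 is replaced by a simple O-alkylation of a phenol; on these two points it is the better. Against it, the carbanion needed is the least acidic of the three in A3, and the usual fate of a triketide ester in base is O-acylation to a 4-hydroxy-2-pyrone, not C-acylation to the carbocycle. The step also places the least certain C–C bond formation on the most advanced intermediate, and it needs a four-ring phenol with one free hydroxyl at B1, which forces orthogonal protection on ring B. The chosen plan ends in a convergent union of fragments with a well-understood mechanism, while this one is linear and longer once the protecting-group changes are counted; the final hydrogenolysis is equal or slightly easier.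

Alternative 3: Three aryl C–O bonds (the hydroxyls at A1, C4 and E4, each para or ortho to ether carbons) are cut back to C–CHO bonds. Pentamer trialdehyde A5 would be oxidised three times by a peracid and the formates cleaved in the same pot to give triphenol A6. In its favour, all four ether bonds could then be made by fluoride displacement next to an aldehyde, with no copper step, three oxidations become one operation, and only ten benzyl ethers are needed; on these points it is the equal or the better, and ring C is handled exactly as in the chosen plan with 20. Against it, the nucleophiles for rings B and D become diols whose two hydroxyls must react in a fixed order with two different electrophiles. For ring D the bond to E must form at the more hindered hydroxyl, a mismatched case that brings protecting groups back. The formyl group on ring A has no ortho oxygen donor, so its aryl migration is the slowest of the three, and an incomplete threefold oxidation on one large molecule would give mixtures that are hard to separate. In the chosen plan each oxidation but the last is run on a small compound with a single aldehyde. Any gain in step count depends on the diol differentiation coming free, which the structure does not promise.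

Key step: step 12

Remark: a ring-by-ring comparison of 10, 18, 20 and 22 with the target puts every oxygen at its proper carbon, so these structures are used unchanged; the design adds only that 10 is the limiting phenol and that both fragment phenols are made through aldehydes.
Assumption: the hydroxybenzaldehydes 1, 5, 11 and 19 are bought as catalogue compounds.

Step 1
Reactants: 1 2,4,6-trihydroxybenzaldehyde
Product: 2 2,4,6-tris(benzyloxy)benzaldehyde
Conditions: BnBr (3.5 equiv), K2CO3, DMF, 60 °C, N2
Reagents that add atoms: benzyl bromide, BrCc1ccccc1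
Why: Williamson ether synthesis; carbonate in a dipolar aprotic solvent favours O- over C-alkylation, the formyl group lowers the carbon nucleophilicity of the phloroglucinol ring, and warming brings the two hydrogen-bonded ortho hydroxyls to react.

Step 2
Reactants: 2 2,4,6-tris(benzyloxy)benzaldehyde
Product: 4 2,4,6-tris(benzyloxy)phenol, via aryl formate 3 (not isolated)
Conditions: mCPBA, CH2Cl2, 0 °C to rt; aq Na2S2O3 wash; then K2CO3 (cat.), MeOH–THF, rt
Reagents that add atoms: mCPBA, OOC(=O)c1cccc(Cl)c1
Why: Baeyer–Villiger oxidation of an electron-rich aryl aldehyde: in the Criegee adduct the aryl group, pushed by two ortho and one para benzyloxy donors, migrates in preference to hydride to give formate 3. Carbonate-catalysed transesterification with methanol then frees the phenol, after the peracid has been destroyed so that the oxidant-sensitive phenol never meets it.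

Step 3
Reactants: 5 2,6-difluoro-4-hydroxybenzaldehyde
Product: 6 4-(benzyloxy)-2,6-difluorobenzaldehyde
Conditions: BnBr, K2CO3, DMF, rt
Reagents that add atoms: benzyl bromide, BrCc1ccccc1
Why: Williamson ether synthesis; at room temperature the para-formyl phenoxide of 5 is too weak a nucleophile to displace fluoride from another molecule, so only O-benzylation should occur.

Step 4
Reactants: 4 2,4,6-tris(benzyloxy)phenol; 6 4-(benzyloxy)-2,6-difluorobenzaldehyde
Product: 8 2,4-bis(benzyloxy)-6-[2,4,6-tris(benzyloxy)phenoxy]benzaldehyde, via monofluoro diaryl ether 7 (not isolated)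
Conditions: Cs2CO3, DMF, 70 °C; then BnOH (3 equiv), Cs2CO3, 90 °C
Reagents that add atoms: benzyl alcohol, OCc1ccccc1
Why: Two nucleophilic aromatic substitutions (addition–elimination through formyl-stabilised Meisenheimer adducts) at the two equivalent fluorides ortho to the formyl group of 6. The crowded phenoxide of 4 enters first, while the ring is most electrophilic, and the aryloxy group it installs deactivates 7 enough that a second molecule of 4 should not follow. The remaining fluoride then yields at higher temperature to the small, more nucleophilic benzyl alkoxide, fluoride being a far better leaving group than aryloxide in this mechanism.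

Step 5
Reactants: 8 2,4-bis(benzyloxy)-6-[2,4,6-tris(benzyloxy)phenoxy]benzaldehyde
Product: 10 2,4-bis(benzyloxy)-6-[2,4,6-tris(benzyloxy)phenoxy]phenol (AB phenol), via aryl formate 9 (not isolated)
Conditions: mCPBA, CH2Cl2, 0 °C to rt; aq Na2S2O3 wash; then K2CO3 (cat.), MeOH–THF, rt
Reagents that add atoms: mCPBA, OOC(=O)c1cccc(Cl)c1
Why: Baeyer–Villiger oxidation followed by formate methanolysis; the formyl-bearing ring has benzyloxy groups ortho and para and an aryloxy group ortho, so aryl migration is strongly favoured and the hydroxyl appears between the two oxygenated neighbours.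

Step 6
Reactants: 11 3,4,5-trihydroxybenzaldehyde
Product: 12 3,4,5-tris(benzyloxy)benzaldehyde
Conditions: BnBr (3.5 equiv), K2CO3, DMF, rt to 50 °C, N2
Reagents that add atoms: benzyl bromide, BrCc1ccccc1
Why: Williamson ether synthesis; exclusion of air protects the pyrogallol-type phenoxides from oxidation until all three oxygens are capped.

Step 7
Reactants: 12 3,4,5-tris(benzyloxy)benzaldehyde
Product: 14 3,4,5-tris(benzyloxy)phenol, via aryl formate 13 (not isolated)
Conditions: mCPBA, CH2Cl2, 0 °C to rt; aq Na2S2O3 wash; then K2CO3 (cat.), MeOH–THF, rt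
Reagents that add atoms: mCPBA, OOC(=O)c1cccc(Cl)c1
Why: Baeyer–Villiger oxidation and methanolysis of the formate; the para benzyloxy group supplies the donation needed for aryl migration.

Step 8
Reactants: 12 3,4,5-tris(benzyloxy)benzaldehyde
Product: 15 2-bromo-3,4,5-tris(benzyloxy)benzaldehyde
Conditions: NBS (1.05 equiv), MeCN, rt, dark
Reagents that add atoms: N-bromosuccinimide, O=C1CCC(=O)N1Br
Why: Electrophilic aromatic bromination; C2 and C6 of 12 are equivalent, each ortho to one and para to another benzyloxy group, the formyl group and the first bromine slow a second substitution, and the benzyl phenyl rings are far less activated than the trialkoxyarene.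

Step 9
Reactants: 14 3,4,5-tris(benzyloxy)phenol; 15 2-bromo-3,4,5-tris(benzyloxy)benzaldehyde
Product: 16 3,4,5-tris(benzyloxy)-2-[3,4,5-tris(benzyloxy)phenoxy]benzaldehyde
Conditions: CuI (20 mol%), picolinic acid (40 mol%), K3PO4, DMSO, 90 °C, Ar
Reagents that add atoms: none
Why: Ullmann diaryl ether synthesis (copper-catalysed C–O coupling); phenol 14 has no ortho substituent, and the bromide of 15, though flanked on both sides, is activated by the ortho formyl group, which withdraws electrons and can coordinate copper. Picolinic acid is a ligand suited to ortho-substituted partners and the phosphate base leaves the non-enolisable aldehyde intact.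

Step 10
Reactants: 16 3,4,5-tris(benzyloxy)-2-[3,4,5-tris(benzyloxy)phenoxy]benzaldehyde
Product: 18 3,4,5-tris(benzyloxy)-2-[3,4,5-tris(benzyloxy)phenoxy]phenol (DE phenol), via aryl formate 17 (not isolated)
Conditions: mCPBA, CH2Cl2, 0 °C to rt; aq Na2S2O3 wash; then K2CO3 (cat.), MeOH–THF, rt
Reagents that add atoms: mCPBA, OOC(=O)c1cccc(Cl)c1
Why: Baeyer–Villiger oxidation and methanolysis; the ortho aryloxy and para benzyloxy donors direct aryl migration, and the new hydroxyl comes out ortho to the ring E ether as required.

Step 11
Reactants: 19 2,4-difluoro-6-hydroxybenzaldehyde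
Product: 20 2-(benzyloxy)-4,6-difluorobenzaldehyde
Conditions: BnBr, K2CO3, DMF, rt
Reagents that add atoms: benzyl bromide, BrCc1ccccc1
Why: Williamson ether synthesis at room temperature, where the hydrogen-bonded, electron-poor phenoxide of 19 alkylates on oxygen and does not attack the fluorinated ring of the product.

Step 12
Reactants: 20 2-(benzyloxy)-4,6-difluorobenzaldehyde; 10 AB phenol; 18 DE phenol
Product: 22 2-(benzyloxy)-4-{2,4-bis(benzyloxy)-6-[2,4,6-tris(benzyloxy)phenoxy]phenoxy}-6-{3,4,5-tris(benzyloxy)-2-[3,4,5-tris(benzyloxy)phenoxy]phenoxy}benzaldehyde (pentamer aldehyde), via para-substituted monofluoride 21 (not isolated)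
Conditions: 10 (1.0 equiv), Cs2CO3, 4 Å MS, degassed DMF, 60 °C; then 18 (1.1 equiv), Cs2CO3, 100 °C
Reagents that add atoms: none
Why: Two nucleophilic aromatic substitutions by addition–elimination on the one-ring core. The cesium phenoxide of 10 adds to C4 of 20, para to the formyl group, to give a Meisenheimer anion whose charge is delocalised onto the carbonyl oxygen, and fluoride leaves to give 21; the closest known reaction type is the displacement of fluoride from 2,4-difluorobenzaldehydes by phenoxides in polar aprotic solvents. Site selectivity between the para and the ortho fluoride is needed: the para carbon has only hydrogens beside it, the ortho carbon lies next to the formyl group, and the attacking oxygen of 10 sits between a benzyloxy and an aryloxy group, so the bulky nucleophile should go para at the lower temperature. The new aryloxy group donates into the ring and lowers its electrophilicity, so 21 should not react further with 10 at 60 °C; selectivity between first and second substitution rests on temperature and on 10 being the limiting phenol. Heating then lets the less hindered phenoxide of 18 displace the remaining ortho fluoride through a second formyl-stabilised Meisenheimer adduct. No ring is closed and no stereocentre is formed; two C–O bonds join two two-ring fragments to the core in one flask. Dry, degassed solvent keeps out hydroxide, which would give phenol by-products, and air, which would oxidise the phenoxides.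

Step 13
Reactants: 22 pentamer aldehyde
Product: 24 2-(benzyloxy)-4-{2,4-bis(benzyloxy)-6-[2,4,6-tris(benzyloxy)phenoxy]phenoxy}-6-{3,4,5-tris(benzyloxy)-2-[3,4,5-tris(benzyloxy)phenoxy]phenoxy}phenol (pentamer phenol, free hydroxyl at C4 of ring C), via pentamer formate 23 (not isolated)
Conditions: mCPBA, CH2Cl2, 0 °C to rt; aq Na2S2O3 wash; then K2CO3 (cat.), MeOH–THF, rt
Reagents that add atoms: mCPBA, OOC(=O)c1cccc(Cl)c1
Why: Baeyer–Villiger oxidation of the only carbonyl group in 22; its ring carries ortho benzyloxy, ortho aryloxy and para aryloxy donors, so the aryl group should migrate to give formate 23. After reductive quench of the peracid, carbonate-catalysed methanolysis reveals the C4 hydroxyl.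

Step 14
Reactants: 24 pentamer phenol
Product: 25 Pseudopentafuhalol D
Conditions: H2 (1 atm), 10% Pd/C, THF–MeOH, rt; filtration and evaporation under Ar
Reagents that add atoms: none
Why: Catalytic hydrogenolysis of the twelve benzyl ethers under neutral conditions; diaryl ether bonds and arene rings are inert to Pd/C at room temperature and atmospheric pressure, and handling under argon keeps the oxidation-prone polyphenol from air.

**Compound list**

1 | 2,4,6-trihydroxybenzaldehyde | O=Cc1c(O)cc(O)cc1O | starting material
2 | 2,4,6-tris(benzyloxy)benzaldehyde | O=Cc1c(OCc9ccccc9)cc(OCc9ccccc9)cc1OCc9ccccc9 | intermediate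
3 | 2,4,6-tris(benzyloxy)phenyl formate | O=COc1c(OCc9ccccc9)cc(OCc9ccccc9)cc1OCc9ccccc9 | intermediate
4 | 2,4,6-tris(benzyloxy)phenol | Oc1c(OCc9ccccc9)cc(OCc9ccccc9)cc1OCc9ccccc9 | intermediate
5 | 2,6-difluoro-4-hydroxybenzaldehyde | O=Cc1c(F)cc(O)cc1F | starting material
6 | 4-(benzyloxy)-2,6-difluorobenzaldehyde | O=Cc1c(F)cc(OCc9ccccc9)cc1F | intermediate
7 | 4-(benzyloxy)-2-fluoro-6-[2,4,6-tris(benzyloxy)phenoxy]benzaldehyde | O=Cc1c(F)cc(OCc9ccccc9)cc1Oc1c(OCc9ccccc9)cc(OCc9ccccc9)cc1OCc9ccccc9 | intermediate
8 | 2,4-bis(benzyloxy)-6-[2,4,6-tris(benzyloxy)phenoxy]benzaldehyde | O=Cc1c(OCc9ccccc9)cc(OCc9ccccc9)cc1Oc1c(OCc9ccccc9)cc(OCc9ccccc9)cc1OCc9ccccc9 | intermediate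
9 | 2,4-bis(benzyloxy)-6-[2,4,6-tris(benzyloxy)phenoxy]phenyl formate | O=COc1c(OCc9ccccc9)cc(OCc9ccccc9)cc1Oc1c(OCc9ccccc9)cc(OCc9ccccc9)cc1OCc9ccccc9 | intermediate
10 | 2,4-bis(benzyloxy)-6-[2,4,6-tris(benzyloxy)phenoxy]phenol (AB phenol) | Oc1c(OCc9ccccc9)cc(OCc9ccccc9)cc1Oc1c(OCc9ccccc9)cc(OCc9ccccc9)cc1OCc9ccccc9 | intermediate
11 | 3,4,5-trihydroxybenzaldehyde | O=Cc1cc(O)c(O)c(O)c1 | starting material
12 | 3,4,5-tris(benzyloxy)benzaldehyde | O=Cc1cc(OCc9ccccc9)c(OCc9ccccc9)c(OCc9ccccc9)c1 | intermediate
13 | 3,4,5-tris(benzyloxy)phenyl formate | O=COc1cc(OCc9ccccc9)c(OCc9ccccc9)c(OCc9ccccc9)c1 | intermediate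
14 | 3,4,5-tris(benzyloxy)phenol | Oc1cc(OCc9ccccc9)c(OCc9ccccc9)c(OCc9ccccc9)c1 | intermediate
15 | 2-bromo-3,4,5-tris(benzyloxy)benzaldehyde | O=Cc1cc(OCc9ccccc9)c(OCc9ccccc9)c(OCc9ccccc9)c1Br | intermediate
16 | 3,4,5-tris(benzyloxy)-2-[3,4,5-tris(benzyloxy)phenoxy]benzaldehyde | O=Cc1cc(OCc9ccccc9)c(OCc9ccccc9)c(OCc9ccccc9)c1Oc1cc(OCc9ccccc9)c(OCc9ccccc9)c(OCc9ccccc9)c1 | intermediate
17 | 3,4,5-tris(benzyloxy)-2-[3,4,5-tris(benzyloxy)phenoxy]phenyl formate | O=COc1cc(OCc9ccccc9)c(OCc9ccccc9)c(OCc9ccccc9)c1Oc1cc(OCc9ccccc9)c(OCc9ccccc9)c(OCc9ccccc9)c1 | intermediate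
18 | 3,4,5-tris(benzyloxy)-2-[3,4,5-tris(benzyloxy)phenoxy]phenol (DE phenol) | Oc1cc(OCc9ccccc9)c(OCc9ccccc9)c(OCc9ccccc9)c1Oc1cc(OCc9ccccc9)c(OCc9ccccc9)c(OCc9ccccc9)c1 | intermediate
19 | 2,4-difluoro-6-hydroxybenzaldehyde | O=Cc1c(O)cc(F)cc1F | starting material
20 | 2-(benzyloxy)-4,6-difluorobenzaldehyde | O=Cc1c(F)cc(F)cc1OCc9ccccc9 | intermediate
21 | 2-(benzyloxy)-6-fluoro-4-{2,4-bis(benzyloxy)-6-[2,4,6-tris(benzyloxy)phenoxy]phenoxy}benzaldehyde | O=Cc1c(F)cc(Oc2c(OCc9ccccc9)cc(OCc9ccccc9)cc2Oc2c(OCc9ccccc9)cc(OCc9ccccc9)cc2OCc9ccccc9)cc1OCc9ccccc9 | intermediate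
22 | pentamer aldehyde (formyl at C4 of ring C, twelve benzyl ethers) | O=Cc1c(Oc2cc(OCc9ccccc9)c(OCc9ccccc9)c(OCc9ccccc9)c2Oc2cc(OCc9ccccc9)c(OCc9ccccc9)c(OCc9ccccc9)c2)cc(Oc2c(OCc9ccccc9)cc(OCc9ccccc9)cc2Oc2c(OCc9ccccc9)cc(OCc9ccccc9)cc2OCc9ccccc9)cc1OCc9ccccc9 | intermediate
23 | pentamer formate (formyloxy at C4 of ring C, twelve benzyl ethers) | O=COc1c(Oc2cc(OCc9ccccc9)c(OCc9ccccc9)c(OCc9ccccc9)c2Oc2cc(OCc9ccccc9)c(OCc9ccccc9)c(OCc9ccccc9)c2)cc(Oc2c(OCc9ccccc9)cc(OCc9ccccc9)cc2Oc2c(OCc9ccccc9)cc(OCc9ccccc9)cc2OCc9ccccc9)cc1OCc9ccccc9 | intermediate
24 | pentamer phenol (free hydroxyl at C4 of ring C, twelve benzyl ethers) | Oc1c(Oc2cc(OCc9ccccc9)c(OCc9ccccc9)c(OCc9ccccc9)c2Oc2cc(OCc9ccccc9)c(OCc9ccccc9)c(OCc9ccccc9)c2)cc(Oc2c(OCc9ccccc9)cc(OCc9ccccc9)cc2Oc2c(OCc9ccccc9)cc(OCc9ccccc9)cc2OCc9ccccc9)cc1OCc9ccccc9 | intermediate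
25 | Pseudopentafuhalol D | Oc1cc(O)c(Oc2cc(O)cc(O)c2Oc2cc(O)c(O)c(Oc3cc(O)c(O)c(O)c3Oc3cc(O)c(O)c(O)c3)c2)c(O)c1 | target

**Step count and risks**

Total: 14 steps. Longest linear sequence: 7 steps (1, 2, 4, 5, 12, 13, 14; the DE branch through 6, 7 or 8, 9, 10, 12, 13, 14 is equally long).

Step 12 (key step). The first substitution may lose site control, with 10 attacking the fluoride ortho to the formyl group or a second molecule of 10 entering. At 100 °C the second phenoxide may exchange with the para aryloxy group, or the second displacement may stall because the ring of 21 carries two oxygen donors. Fallback: the order of the two bonds is written into the leaving groups. Setting out from 10, 2-bromo-4-fluoro-6-hydroxybenzaldehyde F1 (bought) is benzylated (BnBr, K2CO3, DMF) to 2-(benzyloxy)-6-bromo-4-fluorobenzaldehyde F2. The phenoxide of 10 displaces its only fluoride (Cs2CO3, DMF, 60 °C; bromide is a poor leaving group in addition–elimination) to give 2-(benzyloxy)-6-bromo-4-(AB-oxy)benzaldehyde F3, which is isolated. An Ullmann ether synthesis of F3 with 18 (CuI, picolinic acid, K3PO4, DMSO, 90 °C) at the bromide ortho to the formyl group returns to the route at 22.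

Step 4. The doubly ortho-substituted phenoxide of 4 may attack slowly. In the second stage the benzyl alkoxide may add to the formyl group and transfer hydride, or displace the aryloxy group in place of fluoride. Fallback: setting out from 4, 1,3-bis(benzyloxy)-5-bromobenzene F4 (bought, or made by benzylation of 5-bromoresorcinol) is formylated under Vilsmeier–Haack conditions (POCl3, DMF) at the carbon ortho to bromine and para to a benzyloxy group to give 2,4-bis(benzyloxy)-6-bromobenzaldehyde F5. Copper-catalysed Ullmann coupling of F5 with 4 (CuI, picolinic acid, K3PO4, DMSO, 100 °C) installs the ring A oxygen with both benzyl ethers already in place and returns to the route at 8.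

Step 9. Coupling at a bromide flanked by a formyl and a benzyloxy group may be slow, leaving time for protodebromination and base-induced degradation of the aldehyde. Fallback: setting out from 15, Pinnick oxidation (NaClO2, NaH2PO4, 2-methyl-2-butene, t-BuOH–H2O) gives 2-bromo-3,4,5-tris(benzyloxy)benzoic acid F6. The ortho-carboxylate-assisted Ullmann condensation of F6 with 14 (CuI, K2CO3, pyridine–DMF, 120 °C), the classical setting for copper-mediated arylation of phenols, gives 3,4,5-tris(benzyloxy)-2-[3,4,5-tris(benzyloxy)phenoxy]benzoic acid F7. Reduction (BH3·THF) gives {3,4,5-tris(benzyloxy)-2-[3,4,5-tris(benzyloxy)phenoxy]phenyl}methanol F8, and MnO2 in CH2Cl2 returns to the route at 16.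

Step 13. The electrophilic peracid may attack the electron-rich benzyloxy rings, hydride may migrate in place of the aryl group, or the liberated phenol may be oxidised further. Fallback: setting out from 22, chelation-controlled cleavage of the one benzyl ether ortho to the formyl group (MgBr2·OEt2, toluene–Et2O, reflux) gives the pentamer salicylaldehyde F9. A Dakin oxidation (H2O2, NaOH, THF–H2O, 0 °C), which requires the ortho hydroxyl and uses a nucleophilic oxidant, gives the undecabenzyl pentamer catechol F10. Hydrogenolysis of F10 under the conditions of step 14 returns to the route at 25.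

Step 14. Hydrogenolysis may stop short as partly debenzylated intermediates change solubility and foul the catalyst, and the product may oxidise in air during work-up. Fallback: setting out from 24, the benzyl ethers are cleaved by a Lewis acid in place of hydrogen, BCl3 with pentamethylbenzene as a non-basic benzyl cation scavenger in CH2Cl2 at −78 °C followed by a methanol quench, arriving directly at 25; this fallback makes no new compound (F0).

**Further compounds**

F1 | step 12 | 2-bromo-4-fluoro-6-hydroxybenzaldehyde | O=Cc1c(O)cc(F)cc1Br
F2 | step 12 | 2-(benzyloxy)-6-bromo-4-fluorobenzaldehyde | O=Cc1c(Br)cc(F)cc1OCc9ccccc9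
F3 | step 12 | 2-(benzyloxy)-6-bromo-4-{2,4-bis(benzyloxy)-6-[2,4,6-tris(benzyloxy)phenoxy]phenoxy}benzaldehyde | O=Cc1c(Br)cc(Oc2c(OCc9ccccc9)cc(OCc9ccccc9)cc2Oc2c(OCc9ccccc9)cc(OCc9ccccc9)cc2OCc9ccccc9)cc1OCc9ccccc9
F4 | step 4 | 1,3-bis(benzyloxy)-5-bromobenzene | Brc1cc(OCc9ccccc9)cc(OCc9ccccc9)c1
F5 | step 4 | 2,4-bis(benzyloxy)-6-bromobenzaldehyde | O=Cc1c(Br)cc(OCc9ccccc9)cc1OCc9ccccc9
F6 | step 9 | 2-bromo-3,4,5-tris(benzyloxy)benzoic acid | OC(=O)c1cc(OCc9ccccc9)c(OCc9ccccc9)c(OCc9ccccc9)c1Br
F7 | step 9 | 3,4,5-tris(benzyloxy)-2-[3,4,5-tris(benzyloxy)phenoxy]benzoic acid | OC(=O)c1cc(OCc9ccccc9)c(OCc9ccccc9)c(OCc9ccccc9)c1Oc1cc(OCc9ccccc9)c(OCc9ccccc9)c(OCc9ccccc9)c1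
F8 | step 9 | {3,4,5-tris(benzyloxy)-2-[3,4,5-tris(benzyloxy)phenoxy]phenyl}methanol | OCc1cc(OCc9ccccc9)c(OCc9ccccc9)c(OCc9ccccc9)c1Oc1cc(OCc9ccccc9)c(OCc9ccccc9)c(OCc9ccccc9)c1
F9 | step 13 | pentamer salicylaldehyde (formyl at C4 and free hydroxyl at C3 of ring C, eleven benzyl ethers) | O=Cc1c(Oc2cc(OCc9ccccc9)c(OCc9ccccc9)c(OCc9ccccc9)c2Oc2cc(OCc9ccccc9)c(OCc9ccccc9)c(OCc9ccccc9)c2)cc(Oc2c(OCc9ccccc9)cc(OCc9ccccc9)cc2Oc2c(OCc9ccccc9)cc(OCc9ccccc9)cc2OCc9ccccc9)cc1O
F10 | step 13 | pentamer catechol (free hydroxyls at C3 and C4 of ring C, eleven benzyl ethers) | Oc1c(Oc2cc(OCc9ccccc9)c(OCc9ccccc9)c(OCc9ccccc9)c2Oc2cc(OCc9ccccc9)c(OCc9ccccc9)c(OCc9ccccc9)c2)cc(Oc2c(OCc9ccccc9)cc(OCc9ccccc9)cc2Oc2c(OCc9ccccc9)cc(OCc9ccccc9)cc2OCc9ccccc9)cc1O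
F0 | step 14 | none | none
A1 | alternative 1 | racemic 3-(benzyloxy)-4-hydroxy-4-(1-methoxyvinyl)-2-[3,4,5-tris(benzyloxy)phenoxy]cyclobut-2-en-1-one | O=C1C(Oc2cc(OCc9ccccc9)c(OCc9ccccc9)c(OCc9ccccc9)c2)=C(OCc9ccccc9)C1(O)C(=C)OC
A2 | alternative 1 | 3-(benzyloxy)-5-methoxy-2-[3,4,5-tris(benzyloxy)phenoxy]benzene-1,4-diol (DE hydroquinone) | Oc1cc(OC)c(O)c(OCc9ccccc9)c1Oc1cc(OCc9ccccc9)c(OCc9ccccc9)c(OCc9ccccc9)c1
A3 | alternative 2 | methyl 3,5-dioxo-6-(decabenzyl BCDE-aryloxy)hexanoate (triketide ester) | COC(=O)CC(=O)CC(=O)COc1cc(OCc9ccccc9)cc(OCc9ccccc9)c1Oc1cc(OCc9ccccc9)c(OCc9ccccc9)c(Oc2cc(OCc9ccccc9)c(OCc9ccccc9)c(OCc9ccccc9)c2Oc2cc(OCc9ccccc9)c(OCc9ccccc9)c(OCc9ccccc9)c2)c1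
A4 | alternative 2 | decabenzyl pentamer with free ring A triol | Oc1cc(O)c(Oc2cc(OCc9ccccc9)cc(OCc9ccccc9)c2Oc2cc(OCc9ccccc9)c(OCc9ccccc9)c(Oc3cc(OCc9ccccc9)c(OCc9ccccc9)c(OCc9ccccc9)c3Oc3cc(OCc9ccccc9)c(OCc9ccccc9)c(OCc9ccccc9)c3)c2)c(O)c1
A5 | alternative 3 | decabenzyl pentamer trialdehyde (formyl groups at A1, C4 and E4) | O=Cc1cc(OCc9ccccc9)c(Oc2cc(OCc9ccccc9)cc(OCc9ccccc9)c2Oc2cc(OCc9ccccc9)c(C=O)c(Oc3cc(OCc9ccccc9)c(OCc9ccccc9)c(OCc9ccccc9)c3Oc3cc(OCc9ccccc9)c(C=O)c(OCc9ccccc9)c3)c2)c(OCc9ccccc9)c1
A6 | alternative 3 | decabenzyl pentamer triphenol (hydroxyls at A1, C4 and E4) | Oc1cc(OCc9ccccc9)c(Oc2cc(OCc9ccccc9)cc(OCc9ccccc9)c2Oc2cc(OCc9ccccc9)c(O)c(Oc3cc(OCc9ccccc9)c(OCc9ccccc9)c(OCc9ccccc9)c3Oc3cc(OCc9ccccc9)c(O)c(OCc9ccccc9)c3)c2)c(OCc9ccccc9)c1
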